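(The data stem from a simulated flask with made-up constants, noise included.)

Late in the delta and zeta runs target falls while substrate slows down, so the useful reading is the standing ratio [target]/[substrate]. Here substrate sits in the first phase, reagent in the second phase feeds the reaction there, and the two give target.

the same everywhere: substrate 0.23 M
- delta: reagent in the second phase 0.18 M; run made earlier
- zeta: reagent in the second phase 0.41 M; run made earlier
- flask: reagent in the second phase 0.276 M; time 80 min; volume of the second phase over the first 0.50

| run | time / min | target / % | substrate / % |
|---|---|---|---|
| delta | 5.00 | 7.5 | 88.5 |
| delta | 10.0 | 11.6 | 79.0 |
| delta | 20.0 | 16.0 | 69.7 |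
| delta | 30.0 | 14.7 | 67.5 |
| delta | 60.0 | 11.4 | 65.5 |
| zeta | 5.00 | 14.1 | 77.4 |
| zeta | 10.0 | 22.2 | 57.2 |
| zeta | 20.0 | 21.8 | 43.3 |
| zeta | 30.0 | 18.0 | 39.3 |
| zeta | 60.0 | 11.3 | 32.3 |

(each reading ± 0.5 percentage points)

- in the second phase: reagent in the second phase; everything else is in the first
- charges count per volume of the first phase; a concentration in a rate is the amount of a species over the volume of its own phase; every rate counts per litre of the first phase
- the earlier runs hold the two phases in the same ratio of volumes as the flask asked about

1. the target standing at 80 min, as a percentage of the substrate charged
2. the change that raises the amount of target at 80 min, in percent of the substrate charged most ("none" if none brings more than 2 percentage points) (summer / midnight / none)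
3. amount of target at 80 min, in percent of the substrate charged, after summer

- summer: doubling the transfer coefficient of the reagent in the second phase, all else as stated
- midnight: doubling the amount of reagent in the second phase, all else as stated

At 60.0 min target reads 11.4% in delta and 11.3% in zeta, nearly equal, but the standing ratio reads 0.174 in delta and 0.350 in zeta, higher with the larger reagent charge. Between 30.0 min and 60.0 min the ratio, as read, decays with a time constant of 134 min in delta and 111 min in zeta, two readings of like size although the reagent charges differ widely.

That makes the reckoning for the flask a closed form. Interpolating on the reagent charge gives an estimate for the flask at 60.0 min: a ratio of 0.247 and substrate at 51.6%. An exponential decay over the remaining 20.0 min, with the mean time constant 123 min, gives 0.210, the estimate of the flask's standing ratio at the asked time. With substrate held at its interpolated level, ignoring its further slide, this reckoning puts target at 10.9%.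

The forecast, by its own route, says 11%, best change none, and 10% after summer: “Neither helps, so the answer is none.”

The simulation gives 10.5%, and 10.4% after summer. Summer changes target by −0.17 percentage points and midnight by −4.2 points, so the answer is none.

    substrate + reagent in the reaction phase ⇌ target (K = 3.70 M⁻¹, k = 0.00615 M⁻¹ s⁻¹)
    reagent in the reaction phase ⇌ reagent in the second phase, rate k2*([reagent in the reaction phase] - [reagent in the second phase]/K2) per volume of the first phase (partition coefficient = 0.460, kL = 0.00122 s⁻¹)
    reagent in the reaction phase + target → over-reaction product (k = 0.00507 M⁻¹ s⁻¹)
    target ⇌ isomer of the product (K = 0.530, k = 0.0119 s⁻¹)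

Target in the flask is held down in part by the back reaction and the over-reaction acting together: without the first it stands at 31.0%, without the second at 29.0%. The first step runs back, its backward turnover 69% of the forward one, and the estimated standing ratio is here taken as proportional to reagent in the reaction phase: 0.210 over 0.0618 M is 3.40 M⁻¹. The same flask read at 3.0 h holds 0.0351 M of that reagent and 45.1% substrate, so scaling the ratio gives 5.38% target, and that flask stands at 5.66%.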